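**Remark on the structure.** The SMILES is read as (4R,5R) on the cyclohexenone (ring A): the C5 methyl group is cis to the side chain and trans to the C4 methyl group. Ring A is numbered C1 (C=O) to C6; the side chain runs from C1' (on C4) to C10' (on the butenolide, ring B).

## The problem

- Cyclolinteinone joins a 3,4,5-trimethylcyclohex-2-en-1-one (ring A) through its quaternary C4 and a CH2CH2 link (C1', C2') to a chain with two E-trisubstituted alkenes (C3'=C4', C7'=C8') that ends in a 4-substituted furan-2(5H)-one (ring B).
- The only stereocentres are the adjacent pair C4 (all-carbon quaternary, CH3 and CH2R) and C5 (CH3, H). The two groups to be told apart at C4 differ only beyond their first carbon.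
- The chain is achiral and cannot relay stereochemistry, so the pair must be set on the ring itself with absolute control. C5 could steer C4 only by 1,2-induction on a six-membered ring.
- The two E-trisubstituted alkenes sit in a skipped 1,5-relationship and have no thermodynamic bias, so their geometry must be built in.
- The enone excludes organolithium, Grignard, borane and strong hydride reagents after it is formed. The butenolide is a base-labile Michael acceptor with an acidic γ-CH2. The skipped polyene does not tolerate strong acid.
- The enabling feature is that C3 and C5 each carry a methyl group and flank C4. With a second double bond at C5=C6, ring A becomes a cross-conjugated dienone with a mirror plane through C1 and C4, which is 3,4,5-trimethylphenol alkylated at its para carbon.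
- Both stereocentres can therefore come from one enantiotopic-group- and face-selective 1,4-reduction of a flat, achiral ring.

## Retrosynthesis

**C10'–C4 (ring B).** Target 23 is cut between the chain and the butenolide, giving alkyl iodide 20 (used as zinc reagent 22) and commercial 4-bromofuran-2(5H)-one 21. This cut puts the most fragile ring in last, under base-free conditions. Building ring B from an acyclic precursor would cost several steps on the complete skeleton. The forward step must be an sp3–sp2 coupling that leaves the enone and the γ-CH2 alone.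

**C2'–C3'.** Iodide 20 comes from alcohol 19, which is cut between C2' and C3' into ring iodide 9 (as zinc reagent 18) and vinyl iodide 17. The neighbouring cuts are worse:
- C1'–C2' needs a nucleophile or an SN2 reaction at a neopentyl carbon.
- C4–C1' returns to enolate alkylation and gives up the symmetry of the ring.
- C3'=C4' by olefination of a methyl ketone gives poor E/Z control.

The geometry of C3'=C4' is carried in 17, and an alkylzinc iodide tolerates the enone. The coupling must proceed with retention at the alkenyl carbon.

**Chain 17.** The unit C(CH3)=CH–CH2–CH2 occurs twice, so one alkynol, pent-3-yn-1-ol 10, supplies both halves. It gives (E)-vinyl iodide 12 and, through iodide 13, zinc reagent 14. Their coupling gives enynol 15, and a second hydrozirconation–iodination gives 17. Each alkene geometry comes from a syn addition to an alkyne, not from an olefination.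

**C4 handle.** Iodide 9 is traced through alcohol 8 and aldehyde 7 to allyl enone 5. The allyl group is what the dearomatisation delivers; one carbon is removed by ozonolysis. Only chemoselectivity between an isolated alkene or aldehyde and the enone is asked.

**Key cut: C5–H.** Enone 5 is the dihydro derivative of the achiral dienone 4. Reducing the right one of the two enantiotopic C=C bonds, with hydride entering C5 syn to the C4 methyl group, sets C4 and C5 together. The precursor has no stereocentre.

**C4–C1' by dearomatisation.** Dienone 4 is 3,4,5-trimethylphenol 1 allylated at its para carbon with allyltrimethylsilane 2 under oxidation by trivalent iodine. The quaternary carbon is made in one step from a commercial arene, and no stereochemistry is involved.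

## Roads not taken

**Alternative 1:** the most obvious route cuts C4–C1' and C4–CH3 as enolate alkylations (Stork–Danheiser sequence).
- Forward: the vinylogous ester (R)-3-isobutoxy-5-methylcyclohex-2-en-1-one A1 is alkylated at C6 with a homofarnesyl-type iodide and then with MeI to give A2; methyllithium addition and acidic transposition give the enone.
- Why not: A1 derives from an achiral dione and is formed as a racemate, so absolute configuration needs a resolution. The quaternary centre then depends on 1,2-induction from one methyl group. The whole chain must be made first and carried through two strong-base alkylations and an organolithium addition, which forces a protected chain end and a late butenolide construction.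
- The chosen plan takes both stereocentres from one catalyst-controlled step on a twelve-carbon achiral substrate.

**Alternative 2:** C4–C1' by [3,3]-sigmatropic rearrangement.
- Forward: Johnson–Claisen rearrangement of (1S,4R)-2,3,4-trimethylcyclohex-2-en-1-ol A3 transfers the carbinol configuration to C4 and gives ester A4; allylic oxidation of the ring CH2 then gives the enone.
- Why not: A3 already holds two stereocentres, so the problem is moved, not solved. The rearrangement must form a quaternary carbon at a tetrasubstituted alkene next to a tertiary centre, where elimination competes. The late C–H oxidation must choose between the ring CH2 and an allylic methyl group.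
- The step count to iodide 9 is higher than in the chosen plan.

**Alternative 3:** C3–C4 and C5–C6 by Diels–Alder reaction.
- Forward: diene A5 (trimethyl[(4-methoxypenta-1,3-dien-2-yl)oxy]silane) and (Z)-2-methylbut-2-enal A6 would give, after hydrolysis and loss of methanol, aldehyde A7.
- Why not: the C3–C4 bond forms between a fully substituted diene terminus and the α-carbon of a trisubstituted dienophile. A6 isomerises readily to its E isomer under Lewis acids, and the E isomer gives the wrong C4/C5 relationship. No enantioselective version for such a congested pair can be relied on.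
- The chosen plan avoids making a bond between two fully substituted carbons altogether.

Key step: step 2

## Route

**Step 1**
Reactants: 1 3,4,5-trimethylphenol; 2 allyltrimethylsilane
Product: 4 3,4,5-trimethyl-4-(prop-2-en-1-yl)cyclohexa-2,5-dien-1-one, via aryloxy-λ3-iodane 3 (not isolated)
Conditions: PhI(OAc)2 (1.1 equiv), 2 (4 equiv), (CF3)2CHOH/CH2Cl2, −20 to 0 °C; NaHCO3 work-up; product stored cold
Reagents that add atoms: none
Why: Oxidative dearomatisation of a para-alkylphenol by trivalent iodine (ligand exchange to 3, loss of PhI, capture of the phenoxenium ion at the methyl-bearing para carbon by the allylsilane, desilylation) is the known oxidative para-allylation of 4-alkylphenols; para attack gives a dienone that cannot rearomatise, and no stereocentre arises because 4 has a mirror plane through C1 and C4.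

**Step 2**
Reactants: 4 3,4,5-trimethyl-4-(prop-2-en-1-yl)cyclohexa-2,5-dien-1-one
Product: 5 (4R,5R)-3,4,5-trimethyl-4-(prop-2-en-1-yl)cyclohex-2-en-1-one
Conditions: ene-reductase (flavin mononucleotide-dependent Old Yellow Enzyme family, homologue chosen from a panel), NADP+ (cat.), D-glucose, glucose dehydrogenase, K2HPO4/KH2PO4 buffer pH 7.0, DMSO (5% v/v), 30 °C
Reagents that add atoms: none
Why: Proposed new method: ene-reductases reduce an enone C=C by hydride transfer from N5 of the reduced flavin to the β-carbon and protonation of the α-carbon by the active-site tyrosine on the opposite face; here C5 is the β-carbon and C6 the α-carbon of one of the two enantiotopic enone units of 4, and the closest known reaction types are the ene-reductase desymmetrisation of 4,4-disubstituted cyclohexa-2,5-dienones without β-substituents and the ene-reductase reduction of 3-methylcyclohex-2-enone, which have not yet been shown together on a β-methylated dienone. No ring is closed. C5 is set by the face of hydride delivery: with the carbonyl group held by the two hydrogen-bond donors of the active site and the flat ring stacked on the flavin, the small C4 methyl group should point toward the flavin and the allyl group away from it, so hydride should enter C5 syn to the C4 methyl group and leave the C5 methyl group cis to the allyl group. C4 is set by the choice between the enantiotopic double bonds, made by the asymmetric pocket that receives the β-methyl group; members of this family bind enones in normal and flipped modes, so the panel is screened for the one that reduces the double bond reached first on going clockwise from C4 when the ring is viewed from its C4-methyl face with C1 at the bottom. The step needs enantiotopic-group selectivity, face selectivity and arrest after one reduction; arrest is expected because 5 is a non-planar, less electrophilic mono-enone and a 4,4-disubstituted ring cannot be aromatised by the enzyme.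

**Step 3**
Reactants: 5 (4R,5R)-3,4,5-trimethyl-4-(prop-2-en-1-yl)cyclohex-2-en-1-one
Product: 7 2-[(1R,6R)-1,2,6-trimethyl-4-oxocyclohex-2-en-1-yl]acetaldehyde, via ozonide 6 (not isolated)
Conditions: O3, CH2Cl2, Sudan Red 7B indicator, −78 °C; then PPh3, −78 °C to rt
Reagents that add atoms: ozone, [O-][O+]=O
Why: Ozonolysis with reductive work-up; the monosubstituted alkene reacts much faster than the electron-poor trisubstituted enone C=C, the indicator end point limits ozone to one equivalent, and neither stereocentre is enolisable.

**Step 4**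
Reactants: 7 2-[(1R,6R)-1,2,6-trimethyl-4-oxocyclohex-2-en-1-yl]acetaldehyde
Product: 8 (4R,5R)-4-(2-hydroxyethyl)-3,4,5-trimethylcyclohex-2-en-1-one
Conditions: NaBH4, CH2Cl2/EtOH (7:3), −78 °C
Reagents that add atoms: none
Why: Chemoselective low-temperature borohydride reduction; an unhindered aldehyde is reduced far faster than a conjugated β,β-disubstituted ketone.

**Step 5**
Reactants: 8 (4R,5R)-4-(2-hydroxyethyl)-3,4,5-trimethylcyclohex-2-en-1-one
Product: 9 (4R,5R)-4-(2-iodoethyl)-3,4,5-trimethylcyclohex-2-en-1-one
Conditions: I2, PPh3, imidazole, CH2Cl2, 0 °C to rt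
Reagents that add atoms: iodine, II
Why: Appel-type iodination of a primary alcohol by SN2 displacement of the alkoxyphosphonium ion; the neutral conditions leave the enone untouched.

**Step 6**
Reactants: 10 pent-3-yn-1-ol
Product: 12 (E)-4-iodopent-3-en-1-ol, via alkenylzirconocene 11 (not isolated)
Conditions: Cp2Zr(H)Cl (2.5 equiv), THF, 0 to 50 °C; then I2, 0 °C; aqueous work-up
Reagents that add atoms: iodine, II
Why: Hydrozirconation–iodination of a methyl alkyne; the first equivalent of hydride is consumed as the zirconium alkoxide, syn addition with excess reagent equilibrates zirconium to the less hindered methyl-bearing carbon, and iodinolysis with retention gives the (E)-2-iodoalkene, any regioisomer being removed by chromatography.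

**Step 7**
Reactants: 10 pent-3-yn-1-ol
Product: 13 5-iodopent-2-yne
Conditions: I2, PPh3, imidazole, CH2Cl2, 0 °C to rt
Reagents that add atoms: iodine, II
Why: Appel-type iodination of a primary homopropargylic alcohol.

**Step 8**
Reactants: 13 5-iodopent-2-yne; 12 (E)-4-iodopent-3-en-1-ol
Product: 15 (E)-4-methylnon-3-en-7-yn-1-ol, via alkylzinc iodide 14 (not isolated)
Conditions: 13, Zn dust, LiCl, THF, 25–40 °C; then 12 (0.5 equiv), Pd(OAc)2 (2 mol%), SPhos (4 mol%), THF, 25 °C
Reagents that add atoms: none
Why: Zinc insertion into a primary alkyl iodide followed by Negishi sp3–sp2 coupling with retention of the alkene geometry; this catalyst couples organozinc halides in the presence of free hydroxyl groups, and the inexpensive zinc reagent is used in excess.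

**Step 9**
Reactants: 15 (E)-4-methylnon-3-en-7-yn-1-ol
Product: 17 (3E,7E)-8-iodo-4-methylnona-3,7-dien-1-ol, via alkenylzirconocene 16 (not isolated)
Conditions: Cp2Zr(H)Cl (2.5 equiv), THF, 0 to 50 °C; then I2, 0 °C; aqueous work-up
Reagents that add atoms: iodine, II
Why: Same hydrozirconation–iodination as step 6; the trisubstituted alkene is inert to Cp2Zr(H)Cl, and syn addition with zirconium on the methyl-bearing carbon fixes the E geometry of the future C3'=C4' bond.

**Step 10**
Reactants: 9 (4R,5R)-4-(2-iodoethyl)-3,4,5-trimethylcyclohex-2-en-1-one; 17 (3E,7E)-8-iodo-4-methylnona-3,7-dien-1-ol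
Product: 19 (4R,5R)-4-[(3E,7E)-10-hydroxy-3,7-dimethyldeca-3,7-dien-1-yl]-3,4,5-trimethylcyclohex-2-en-1-one, via alkylzinc iodide 18 (not isolated)
Conditions: 9, Zn dust, LiCl, THF, 35 °C; then 17 (1.2 equiv), Pd(OAc)2 (3 mol%), SPhos (6 mol%), THF, 25 °C
Reagents that add atoms: none
Why: Negishi sp3–sp2 coupling; alkylzinc iodides do not add to enones or ketones, the reacting CH2 is primary, the alkenyl iodide couples with retention, and no stereocentre is touched.

**Step 11**
Reactants: 19 (4R,5R)-4-[(3E,7E)-10-hydroxy-3,7-dimethyldeca-3,7-dien-1-yl]-3,4,5-trimethylcyclohex-2-en-1-one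
Product: 20 (4R,5R)-4-[(3E,7E)-10-iodo-3,7-dimethyldeca-3,7-dien-1-yl]-3,4,5-trimethylcyclohex-2-en-1-one
Conditions: I2, PPh3, imidazole, CH2Cl2, 0 °C to rt
Reagents that add atoms: iodine, II
Why: Appel-type iodination of the primary alcohol; the conditions are neutral and leave the enone and the trisubstituted alkenes alone.

**Step 12**
Reactants: 20 (4R,5R)-4-[(3E,7E)-10-iodo-3,7-dimethyldeca-3,7-dien-1-yl]-3,4,5-trimethylcyclohex-2-en-1-one; 21 4-bromofuran-2(5H)-one
Product: 23 cyclolinteinone [4-{(3E,7E)-4,8-dimethyl-10-[(1R,6R)-1,2,6-trimethyl-4-oxocyclohex-2-en-1-yl]deca-3,7-dien-1-yl}furan-2(5H)-one], via alkylzinc iodide 22 (not isolated)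
Conditions: 20, Zn dust, LiCl, THF, 35 °C; then 21 (1.3 equiv), Pd(PPh3)4 (5 mol%), THF, 25–40 °C
Reagents that add atoms: none
Why: Negishi coupling of an alkylzinc iodide with a β-bromo-α,β-unsaturated lactone (a vinylogous acyl bromide that adds readily to zerovalent palladium); the step is base-free, so the butenolide γ-CH2 and the enone are not deprotonated, and ring B is installed last.

## Compound list

(Cyclopentadienyl ligands are drawn σ-bonded in the SMILES of 11 and 16.)

1 | 3,4,5-trimethylphenol | Cc1cc(O)cc(C)c1C | starting material
2 | allyltrimethylsilane | C=CC[Si](C)(C)C | starting material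
3 | acetoxy(phenyl)(3,4,5-trimethylphenoxy)-λ3-iodane | CC(=O)OI(Oc1cc(C)c(C)c(C)c1)c1ccccc1 | intermediate
4 | 3,4,5-trimethyl-4-(prop-2-en-1-yl)cyclohexa-2,5-dien-1-one | CC1=CC(=O)C=C(C)C1(C)CC=C | intermediate
5 | (4R,5R)-3,4,5-trimethyl-4-(prop-2-en-1-yl)cyclohex-2-en-1-one | CC1=CC(=O)C[C@@H](C)[C@@]1(C)CC=C | intermediate
6 | (4R,5R)-3,4,5-trimethyl-4-(1,2,4-trioxolan-3-ylmethyl)cyclohex-2-en-1-one (epimers at the trioxolane carbon) | CC1=CC(=O)C[C@@H](C)[C@@]1(C)CC1OCOO1 | intermediate
7 | 2-[(1R,6R)-1,2,6-trimethyl-4-oxocyclohex-2-en-1-yl]acetaldehyde | CC1=CC(=O)C[C@@H](C)[C@@]1(C)CC=O | intermediate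
8 | (4R,5R)-4-(2-hydroxyethyl)-3,4,5-trimethylcyclohex-2-en-1-one | CC1=CC(=O)C[C@@H](C)[C@@]1(C)CCO | intermediate
9 | (4R,5R)-4-(2-iodoethyl)-3,4,5-trimethylcyclohex-2-en-1-one | CC1=CC(=O)C[C@@H](C)[C@@]1(C)CCI | intermediate
10 | pent-3-yn-1-ol | CC#CCCO | starting material
11 | chlorobis(cyclopentadienyl)[(2E)-5-{[chlorobis(cyclopentadienyl)zirconio]oxy}pent-2-en-2-yl]zirconium | C/C(=C\CCO[Zr](Cl)(C1C=CC=C1)C1C=CC=C1)[Zr](Cl)(C1C=CC=C1)C1C=CC=C1 | intermediate
12 | (E)-4-iodopent-3-en-1-ol | C/C(I)=C\CCO | intermediate
13 | 5-iodopent-2-yne | CC#CCCI | intermediate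
14 | iodo(pent-3-yn-1-yl)zinc | CC#CCC[Zn]I | intermediate
15 | (E)-4-methylnon-3-en-7-yn-1-ol | CC#CCC/C(C)=C/CCO | intermediate
16 | chlorobis(cyclopentadienyl)[(2E,6E)-9-{[chlorobis(cyclopentadienyl)zirconio]oxy}-6-methylnona-2,6-dien-2-yl]zirconium | C/C(=C\CC/C(C)=C/CCO[Zr](Cl)(C1C=CC=C1)C1C=CC=C1)[Zr](Cl)(C1C=CC=C1)C1C=CC=C1 | intermediate
17 | (3E,7E)-8-iodo-4-methylnona-3,7-dien-1-ol | C/C(I)=C\CC/C(C)=C/CCO | intermediate
18 | iodo{2-[(1R,6R)-1,2,6-trimethyl-4-oxocyclohex-2-en-1-yl]ethyl}zinc | CC1=CC(=O)C[C@@H](C)[C@@]1(C)CC[Zn]I | intermediate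
19 | (4R,5R)-4-[(3E,7E)-10-hydroxy-3,7-dimethyldeca-3,7-dien-1-yl]-3,4,5-trimethylcyclohex-2-en-1-one | CC1=CC(=O)C[C@@H](C)[C@@]1(C)CC/C(C)=C/CC/C(C)=C/CCO | intermediate
20 | (4R,5R)-4-[(3E,7E)-10-iodo-3,7-dimethyldeca-3,7-dien-1-yl]-3,4,5-trimethylcyclohex-2-en-1-one | CC1=CC(=O)C[C@@H](C)[C@@]1(C)CC/C(C)=C/CC/C(C)=C/CCI | intermediate
21 | 4-bromofuran-2(5H)-one | O=C1C=C(Br)CO1 | starting material
22 | iodo{(3E,7E)-4,8-dimethyl-10-[(1R,6R)-1,2,6-trimethyl-4-oxocyclohex-2-en-1-yl]deca-3,7-dien-1-yl}zinc | CC1=CC(=O)C[C@@H](C)[C@@]1(C)CC/C(C)=C/CC/C(C)=C/CC[Zn]I | intermediate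
23 | cyclolinteinone | CC1=CC(=O)C[C@@H](C)[C@@]1(C)CC/C(C)=C/CC/C(C)=C/CCC1=CC(=O)OC1 | target

## Step count and risks

Total: 12 steps. Longest linear sequence: 8 steps (1–5, 10–12). The chain branch (steps 6–9) joins at step 10.

**Step 2 (key step).**
- What may go wrong: no turnover, because the β-carbon C5 is fully substituted and lies next to the quaternary C4, so the ring may not reach the flavin. Alternatively, every available homologue may reduce the other enantiotopic double bond.
- Fallback (known chemistry; sets out from 4, returns at 5): the copper hydride-catalysed asymmetric 1,4-reduction established for 3-alkylcyclohex-2-enones. Dienone 4 with Cu(OAc)2, DTBM-SEGPHOS and PhMe2SiH in toluene at −35 °C should give the silyl dienol ether dimethyl(phenyl){[(3R,4R)-3,4,5-trimethyl-4-(prop-2-en-1-yl)cyclohexa-1,5-dien-1-yl]oxy}silane F1. F1 is no longer an enone and is protected from a second reduction; aqueous HCl in THF releases 5.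
- The ligand enantiomer is chosen on 3-methylcyclohex-2-enone as a model for the required face at C5. Here the ligand fixes C5 only, and C4 depends on the small steric difference between the methyl and allyl faces. The C4 epimer (4S,5R)-3,4,5-trimethyl-4-(prop-2-en-1-yl)cyclohex-2-en-1-one F2 is therefore expected alongside 5 and is removed by chromatography.

**Step 1.**
- What may go wrong: attack of the allylsilane at the unsubstituted ortho carbons, which rearomatises to an allylphenol, or capture of the cation by acetate. Both are favoured because the para carbon is flanked by two methyl groups.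
- Fallback (sets out from 1, returns at 4): block the ortho positions. Br2 (2 equiv) in AcOH gives 2,6-dibromo-3,4,5-trimethylphenol F3. The same oxidative allylation then has only the para carbon open and gives 2,6-dibromo-3,4,5-trimethyl-4-(prop-2-en-1-yl)cyclohexa-2,5-dien-1-one F4. Palladium-catalysed hydrodebromination (Pd(PPh3)4, Bu3SnH, THF, rt) returns 4.

**Step 10.**
- What may go wrong: protonolysis of the valuable zinc reagent 18 by the free hydroxyl group of 17, competing with a slow transmetalation at the α-branched alkenylpalladium intermediate.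
- Fallback (sets out from 17, returns at 19): give up the protecting-group-free coupling. TBSCl and imidazole convert 17 into tert-butyl{[(3E,7E)-8-iodo-4-methylnona-3,7-dien-1-yl]oxy}dimethylsilane F5. Coupling of F5 with 18 (PdCl2(dppf), THF) gives the silyl ether (4R,5R)-4-[(3E,7E)-10-{[tert-butyl(dimethyl)silyl]oxy}-3,7-dimethyldeca-3,7-dien-1-yl]-3,4,5-trimethylcyclohex-2-en-1-one F6, and HF·pyridine in THF releases 19.

**Step 12.**
- What may go wrong: consumption of the nucleophile-sensitive bromobutenolide 21 by ring opening, conjugate addition without bromide loss, or reductive debromination, faster than cross-coupling.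
- Fallback (sets out from 20 through zinc reagent 22, returns at 23): build ring B by ring-closing metathesis.
  - Reagent 22 is coupled with 2-bromoprop-2-en-1-ol (Pd(OAc)2, SPhos) to give (4R,5R)-4-[(3E,7E)-11-(hydroxymethyl)-3,7-dimethyldodeca-3,7,11-trien-1-yl]-3,4,5-trimethylcyclohex-2-en-1-one F7.
  - Acryloyl chloride and Et3N give (5E,9E)-6,10-dimethyl-2-methylidene-12-[(1R,6R)-1,2,6-trimethyl-4-oxocyclohex-2-en-1-yl]dodeca-5,9-dien-1-yl prop-2-enoate F8.
  - Second-generation Grubbs catalyst in CH2Cl2 at 40 °C closes the butenolide to 23.

## Further compounds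

F1 | step 2 | dimethyl(phenyl){[(3R,4R)-3,4,5-trimethyl-4-(prop-2-en-1-yl)cyclohexa-1,5-dien-1-yl]oxy}silane | CC1=CC(O[Si](C)(C)c2ccccc2)=C[C@@H](C)[C@@]1(C)CC=C
F2 | step 2 | (4S,5R)-3,4,5-trimethyl-4-(prop-2-en-1-yl)cyclohex-2-en-1-one | CC1=CC(=O)C[C@@H](C)[C@]1(C)CC=C
F3 | step 1 | 2,6-dibromo-3,4,5-trimethylphenol | Cc1c(C)c(Br)c(O)c(Br)c1C
F4 | step 1 | 2,6-dibromo-3,4,5-trimethyl-4-(prop-2-en-1-yl)cyclohexa-2,5-dien-1-one | CC1=C(Br)C(=O)C(Br)=C(C)C1(C)CC=C
F5 | step 10 | tert-butyl{[(3E,7E)-8-iodo-4-methylnona-3,7-dien-1-yl]oxy}dimethylsilane | C/C(I)=C\CC/C(C)=C/CCO[Si](C)(C)C(C)(C)C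
F6 | step 10 | (4R,5R)-4-[(3E,7E)-10-{[tert-butyl(dimethyl)silyl]oxy}-3,7-dimethyldeca-3,7-dien-1-yl]-3,4,5-trimethylcyclohex-2-en-1-one | CC1=CC(=O)C[C@@H](C)[C@@]1(C)CC/C(C)=C/CC/C(C)=C/CCO[Si](C)(C)C(C)(C)C
F7 | step 12 | (4R,5R)-4-[(3E,7E)-11-(hydroxymethyl)-3,7-dimethyldodeca-3,7,11-trien-1-yl]-3,4,5-trimethylcyclohex-2-en-1-one | CC1=CC(=O)C[C@@H](C)[C@@]1(C)CC/C(C)=C/CC/C(C)=C/CCC(=C)CO
F8 | step 12 | (5E,9E)-6,10-dimethyl-2-methylidene-12-[(1R,6R)-1,2,6-trimethyl-4-oxocyclohex-2-en-1-yl]dodeca-5,9-dien-1-yl prop-2-enoate | CC1=CC(=O)C[C@@H](C)[C@@]1(C)CC/C(C)=C/CC/C(C)=C/CCC(=C)COC(=O)C=C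
A1 | alternative 1 | (R)-3-isobutoxy-5-methylcyclohex-2-en-1-one | O=C1C=C(OCC(C)C)C[C@@H](C)C1
A2 | alternative 1 | (5R,6R)-6-[(3E,7E)-10-{[tert-butyl(dimethyl)silyl]oxy}-3,7-dimethyldeca-3,7-dien-1-yl]-3-isobutoxy-5,6-dimethylcyclohex-2-en-1-one | O=C1C=C(OCC(C)C)C[C@@H](C)[C@@]1(C)CC/C(C)=C/CC/C(C)=C/CCO[Si](C)(C)C(C)(C)C
A3 | alternative 2 | (1S,4R)-2,3,4-trimethylcyclohex-2-en-1-ol | C[C@@H]1CC[C@H](O)C(C)=C1C
A4 | alternative 2 | ethyl 2-[(1R,6R)-1,2,6-trimethylcyclohex-2-en-1-yl]acetate | CC1=CCC[C@@H](C)[C@@]1(C)CC(=O)OCC
A5 | alternative 3 | trimethyl[(4-methoxypenta-1,3-dien-2-yl)oxy]silane | C=C(O[Si](C)(C)C)C=C(C)OC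
A6 | alternative 3 | (Z)-2-methylbut-2-enal | C/C=C(/C)C=O
A7 | alternative 3 | (1R,6R)-1,2,6-trimethyl-4-oxocyclohex-2-ene-1-carbaldehyde | CC1=CC(=O)C[C@@H](C)[C@@]1(C)C=O
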